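**Retrosynthetic overview**

1. Target 30 ⇐ decabenzyl ether 29 (global debenzylation). 29 ⇐ sulfonium salt 18 + sulfone 25 by a reagent-controlled [4+1] annulation that forms C2–C3 and then closes furan ring 2 at O1–C2.
2. Enabling feature: in furan ring 2 (the dihydrofuran fused to the styryl-bearing ring) O1, C7a, C3a and C3 form an ortho-hydroxybenzyl unit whose C3a lies between two ring oxygens, so C3 can be unmasked as the methide carbon of an ortho-quinone methide. C2 is a benzylic carbon of the 2,4-dioxygenated central ring and can be delivered as an aryl-stabilised sulfonium ylide on a chiral sulfide.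
3. 18 ⇐ furan ring 1 (the dihydrofuran fused to the central ring), built by enantioselective Rh-carbene C–H insertion (C2–C3, cis) and acid epimerisation at C2 to trans, then Br → CHO → CH2OH → sulfonium.
4. 25 ⇐ 4-bromo-2,6-difluorobenzaldehyde by SNAr, Heck reaction (stilbene), chelation-controlled mono-debenzylation, aryl Grignard addition and sulfination.
5. Ring order: furan ring 1 (steps 8 and 9), then furan ring 2 (step 19); all ten phenols travel as benzyl ethers.

Key step: step 19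

Remark: the sense of asymmetric induction written for Rh2(R-PTAD)4 (step 8) is assumed; this controller is available as either enantiomer, and its antipode would be used if the opposite sense were found. Sulfide 17 (step 19), also available as either enantiomer, is used as the one that delivers the drawn configuration.

**Route**

Step 1
Reactants: 1 2,4-bis(benzyloxy)benzaldehyde
Product: 2 [2,4-bis(benzyloxy)phenyl]methanol
Conditions: NaBH4, MeOH/THF, 0 °C
Reagents that add atoms: none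
Why: Borohydride reduction of an aryl aldehyde to the benzylic alcohol; no stereocentre is formed.

Step 2
Reactants: 3 5-bromo-2,4-dihydroxybenzaldehyde
Product: 4 4-(benzyloxy)-5-bromo-2-hydroxybenzaldehyde
Conditions: BnBr (1.05 equiv), CsHCO3, MeCN, 80 °C
Reagents that add atoms: benzyl bromide, BrCc1ccccc1
Why: Williamson etherification that should be selective for the 4-hydroxyl, because the 2-hydroxyl is hydrogen-bonded to the formyl group and is less nucleophilic; no stereocentre is formed.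

Step 3
Reactants: 4 4-(benzyloxy)-5-bromo-2-hydroxybenzaldehyde; 2 [2,4-bis(benzyloxy)phenyl]methanol
Product: 5 4-(benzyloxy)-2-{[2,4-bis(benzyloxy)phenyl]methoxy}-5-bromobenzaldehyde
Conditions: PPh3, DIAD, THF, 0 °C to 23 °C
Reagents that add atoms: none
Why: Mitsunobu etherification of the acidic chelated phenol with the primary benzylic alcohol installs the ether whose methylene becomes C2 of furan ring 1, and avoids the unstable 2,4-dialkoxybenzyl halide.

Step 4
Reactants: 6 1,3-bis(benzyloxy)-5-bromobenzene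
Product: 7 [3,5-bis(benzyloxy)phenyl]magnesium bromide (titrated THF solution, kept under argon and drawn on in steps 5 and 17)
Conditions: Mg turnings, I2 (cat.), THF, 40 °C
Reagents that add atoms: magnesium, [Mg]
Why: Grignard reagent formation by insertion of magnesium into the aryl C–Br bond; the aryl benzyl ethers are inert to it, the solution should keep under argon, and no stereocentre is formed.

Step 5
Reactants: 5 4-(benzyloxy)-2-{[2,4-bis(benzyloxy)phenyl]methoxy}-5-bromobenzaldehyde; 7 [3,5-bis(benzyloxy)phenyl]magnesium bromide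
Product: 8 (4-(benzyloxy)-2-{[2,4-bis(benzyloxy)phenyl]methoxy}-5-bromophenyl)[3,5-bis(benzyloxy)phenyl]methanol (racemic)
Conditions: 7 (1.2 equiv, THF solution), THF, 0 °C; then H2O
Reagents that add atoms: none
Why: Grignard addition to the aldehyde should be much faster than magnesium–bromine exchange at the aryl bromide; the carbinol centre is racemic and is removed in step 6.

Step 6
Reactants: 8 the racemic diaryl carbinol
Product: 9 (4-(benzyloxy)-2-{[2,4-bis(benzyloxy)phenyl]methoxy}-5-bromophenyl)[3,5-bis(benzyloxy)phenyl]methanone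
Conditions: MnO2 (10 equiv), CH2Cl2, 23 °C
Reagents that add atoms: none
Why: MnO2 oxidation of a doubly benzylic alcohol to the benzophenone.

Step 7
Reactants: 9 the benzophenone
Product: 10 hydrazone of 9 (E/Z mixture)
Conditions: N2H4·H2O (10 equiv), AcOH (cat.), EtOH, 90 °C, sealed tube
Reagents that add atoms: hydrazine (as hydrate), NN
Why: Condensation of a 2-alkoxybenzophenone with hydrazine gives the hydrazone that serves as precursor of a diaryldiazomethane.

Step 8
Reactants: 10 hydrazone of 9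
Product: 12 (2S,3R)-6-(benzyloxy)-2-[2,4-bis(benzyloxy)phenyl]-3-[3,5-bis(benzyloxy)phenyl]-5-bromo-2,3-dihydro-1-benzofuran (cis), via diazo compound 11 (not isolated)
Conditions: MnO2 (8 equiv), CH2Cl2, 0 °C, filter; then Rh2(R-PTAD)4 (dirhodium tetrakis[(R)-(1-adamantyl)(N-phthalimido)acetate], 1 mol %), CH2Cl2, −20 °C to 23 °C
Reagents that add atoms: none
Why: Dehydrogenation to the diaryldiazomethane and dirhodium-catalysed loss of N2 give a donor/donor carbene that undergoes 1,5 C–H insertion into the adjacent benzylic ether C–H bond, a reaction type known for cis-2,3-diaryl-2,3-dihydrobenzofurans; the chiral carboxylate ligands select the carbene face and set C3 as R, with C2 following as S in the cis ring.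

Step 9
Reactants: 12 the cis-(2S,3R) dihydrobenzofuran
Product: 13 (2R,3R)-6-(benzyloxy)-2-[2,4-bis(benzyloxy)phenyl]-3-[3,5-bis(benzyloxy)phenyl]-5-bromo-2,3-dihydro-1-benzofuran (trans)
Conditions: CF3CO2H (2 equiv), CH2Cl2, 0 °C
Reagents that add atoms: none
Why: Acid reversibly ionises the O1–C2 bond, which is benzylic to the 2,4-dialkoxyphenyl ring, and reclosure should give the thermodynamically preferred trans isomer; C3 is untouched, so (2S,3R) becomes (2R,3R).

Step 10
Reactants: 13 the trans-(2R,3R) bromide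
Product: 15 (2R,3R)-6-(benzyloxy)-2-[2,4-bis(benzyloxy)phenyl]-3-[3,5-bis(benzyloxy)phenyl]-2,3-dihydro-1-benzofuran-5-carbaldehyde, via aryllithium 14 (not isolated)
Conditions: n-BuLi (1.05 equiv), THF, −78 °C; DMF, −78 °C to 0 °C; then H2O
Reagents that add atoms: N,N-dimethylformamide, CN(C)C=O
Why: Bromine–lithium exchange at −78 °C should outpace deprotonation at C3, and formylation of the aryllithium with DMF gives the aldehyde with both ring stereocentres intact.

Step 11
Reactants: 15 the 5-carbaldehyde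
Product: 16 [(2R,3R)-6-(benzyloxy)-2-[2,4-bis(benzyloxy)phenyl]-3-[3,5-bis(benzyloxy)phenyl]-2,3-dihydro-1-benzofuran-5-yl]methanol
Conditions: NaBH4, THF/MeOH, 0 °C
Reagents that add atoms: none
Why: Borohydride reduction of the aldehyde to the benzylic alcohol.

Step 12
Reactants: 16 the benzylic alcohol; 17 4,7,7-trimethyl-6-thiabicyclo[3.2.1]octane (isothiocineole, enantiomer giving the (2R,3R) ring in step 19)
Product: 18 6-{[(2R,3R)-6-(benzyloxy)-2-[2,4-bis(benzyloxy)phenyl]-3-[3,5-bis(benzyloxy)phenyl]-2,3-dihydro-1-benzofuran-5-yl]methyl}-4,7,7-trimethyl-6-thiabicyclo[3.2.1]octan-6-ium tetrafluoroborate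
Conditions: 17 (2 equiv), HBF4·OEt2 (1.0 equiv), CH2Cl2, −40 °C to 0 °C; precipitation with Et2O
Reagents that add atoms: tetrafluoroboric acid, [H+].F[B-](F)(F)F
Why: Acid-promoted ionisation of the electron-rich benzylic alcohol and capture of the cation by the sulfide (S-alkylation of a sulfide, known for benzylic alcohols) gives the sulfonium salt; low temperature and the non-nucleophilic counter-ion should keep it intact, and alkylation on the less hindered lone pair should give one configuration at sulfur.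

Step 13
Reactants: 1 2,4-bis(benzyloxy)benzaldehyde
Product: 19 2,4-bis(benzyloxy)-1-ethenylbenzene
Conditions: Ph3PCH3Br, KOtBu, THF, 0 °C to 23 °C
Reagents that add atoms: methyltriphenylphosphonium bromide, C[P+](c1ccccc1)(c1ccccc1)c1ccccc1.[Br-]
Why: Wittig methylenation of the aldehyde.

Step 14
Reactants: 20 4-bromo-2,6-difluorobenzaldehyde
Product: 21 2,6-bis(benzyloxy)-4-bromobenzaldehyde
Conditions: BnOH (2.2 equiv), NaH (2.3 equiv), THF/DMF, 0 °C to 23 °C
Reagents that add atoms: benzyl alcohol, OCc1ccccc1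
Why: Twofold nucleophilic aromatic substitution of the two fluorides, both activated by the ortho formyl group; fluoride should be displaced far faster than the para bromide.

Step 15
Reactants: 21 2,6-bis(benzyloxy)-4-bromobenzaldehyde; 19 2,4-bis(benzyloxy)-1-ethenylbenzene
Product: 22 2,6-bis(benzyloxy)-4-{(E)-2-[2,4-bis(benzyloxy)phenyl]ethenyl}benzaldehyde
Conditions: Pd(OAc)2 (5 mol %), P(o-tol)3 (10 mol %), Et3N, DMF, 100 °C
Reagents that add atoms: none
Why: Heck reaction of the aryl bromide, activated by the para formyl group, with the styrene; syn beta-hydride elimination should give the E stilbene.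

Step 16
Reactants: 22 the stilbene aldehyde
Product: 23 2-(benzyloxy)-4-{(E)-2-[2,4-bis(benzyloxy)phenyl]ethenyl}-6-hydroxybenzaldehyde
Conditions: MgBr2·OEt2 (1.2 equiv), toluene/Et2O, 60 °C; then H2O
Reagents that add atoms: none
Why: Chelation of MgBr2 between the formyl oxygen and one ortho ether oxygen activates that benzyl ether for attack by bromide (known selective cleavage of benzyl ethers ortho to a carbonyl); the magnesium phenoxide chelate then deactivates the second ortho ether, and the two remote benzyl ethers lack the chelating carbonyl.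

Step 17
Reactants: 23 the salicylaldehyde; 7 [3,5-bis(benzyloxy)phenyl]magnesium bromide
Product: 24 3-(benzyloxy)-2-{[3,5-bis(benzyloxy)phenyl](hydroxy)methyl}-5-{(E)-2-[2,4-bis(benzyloxy)phenyl]ethenyl}phenol (racemic)
Conditions: 7 (2.3 equiv, THF solution), THF, −20 °C to 0 °C; then H2O
Reagents that add atoms: none
Why: Grignard addition to the salicylaldehyde (the first equivalent is consumed by the phenol) gives the ortho-hydroxybenzhydrol; its carbinol centre is racemic and is erased in step 19.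

Step 18
Reactants: 24 the ortho-hydroxybenzhydrol
Product: 25 3-(benzyloxy)-2-{[3,5-bis(benzyloxy)phenyl](4-methylbenzenesulfonyl)methyl}-5-{(E)-2-[2,4-bis(benzyloxy)phenyl]ethenyl}phenol (racemic)
Conditions: sodium 4-methylbenzenesulfinate (3 equiv), HCO2H, CH2Cl2/H2O, 23 °C
Reagents that add atoms: sodium 4-methylbenzenesulfinate, Cc1ccc(cc1)S(=O)[O-].[Na+]
Why: Mild acid ionises the doubly benzylic alcohol and the sulfinate captures the cation at sulfur, giving a bench-stable 2-(sulfonylalkyl)phenol, a known base-triggered precursor of ortho-quinone methides.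

Step 19
Reactants: 25 the sulfone; 18 the sulfonium tetrafluoroborate
Product: 29 decabenzyl ether of the target (each dihydrofuran ring trans-2R,3R), via ortho-quinone methide 26 (not isolated), via sulfonium ylide 27 (not isolated), via betaine 28 (not isolated)
Conditions: 25 (1.0 equiv), 18 (1.2 equiv), Cs2CO3 (3 equiv), CH2Cl2, −20 °C to 23 °C
Reagents that add atoms: none
Why: Proposed new method: Cs2CO3 deprotonates the phenol of 25, which expels 4-methylbenzenesulfinate to give ortho-quinone methide 26, and deprotonates 18 to the benzylic ylide 27; conjugate addition of the ylide carbon to the exocyclic methide carbon (which restores aromaticity) forms C2–C3 in betaine 28, and the phenoxide then displaces the sulfide to form O1–C2. The closest known reactions are the [4+1] annulations of carbonyl-stabilised sulfonium and ammonium ylides with ortho-quinone methides released from 2-(sulfonylalkyl)phenols, and the epoxidation of aldehydes by isothiocineole-derived benzylic ylides; new here is an aryl-stabilised chiral ylide on an ortho-quinone methide. The dihydrofuran ring closes in 5-exo-tet mode with inversion at C2. C2 is controlled by the ylide face left open by the chosen enantiomer of the bicyclic sulfide, and C3 by the anti approach of the methide that keeps the two aryl groups apart, so that inversion at C2 should give the trans (2R,3R) ring; the remote stereocentres of 18 should not interfere. The step needs conjugate addition to win over dimerisation of 26 and over attack of sulfinate on 18, which the slow release of the hindered, styryl-conjugated 26 and the insolubility of the caesium sulfinate in CH2Cl2 should secure. Any cis isomer would carry the wrong C3 configuration and would be removed by chromatography, not equilibrated.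

Step 20
Reactants: 29 decabenzyl ether of the target
Product: 30 target
Conditions: BCl3 (1 M in CH2Cl2, 20 equiv), C6HMe5 (30 equiv), CH2Cl2, −78 °C; then MeOH, −78 °C to 0 °C
Reagents that add atoms: none
Why: BCl3 cleaves aryl benzyl ethers at −78 °C while pentamethylbenzene captures the benzyl cations by Friedel–Crafts alkylation (a known cation-scavenger debenzylation that spares the stilbene, which hydrogenolysis would reduce); the boron aryloxides formed should lower the donor strength of the rings that could ionise the two C2–O bonds, and a ring that opens should reclose to the trans form.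

**Compound list**

1 | 2,4-bis(benzyloxy)benzaldehyde | O=Cc1ccc(OCc2ccccc2)cc1OCc1ccccc1 | starting material
2 | [2,4-bis(benzyloxy)phenyl]methanol | OCc1ccc(OCc2ccccc2)cc1OCc1ccccc1 | intermediate
3 | 5-bromo-2,4-dihydroxybenzaldehyde | O=Cc1cc(Br)c(O)cc1O | starting material
4 | 4-(benzyloxy)-5-bromo-2-hydroxybenzaldehyde | O=Cc1cc(Br)c(OCc2ccccc2)cc1O | intermediate
5 | 4-(benzyloxy)-2-{[2,4-bis(benzyloxy)phenyl]methoxy}-5-bromobenzaldehyde | O=Cc1cc(Br)c(OCc2ccccc2)cc1OCc1ccc(OCc2ccccc2)cc1OCc1ccccc1 | intermediate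
6 | 1,3-bis(benzyloxy)-5-bromobenzene | Brc1cc(OCc2ccccc2)cc(OCc2ccccc2)c1 | starting material
7 | [3,5-bis(benzyloxy)phenyl]magnesium bromide (titrated THF solution) | Br[Mg]c1cc(OCc2ccccc2)cc(OCc2ccccc2)c1 | intermediate
8 | (4-(benzyloxy)-2-{[2,4-bis(benzyloxy)phenyl]methoxy}-5-bromophenyl)[3,5-bis(benzyloxy)phenyl]methanol, racemic | OC(c1cc(OCc2ccccc2)cc(OCc2ccccc2)c1)c1cc(Br)c(OCc2ccccc2)cc1OCc1ccc(OCc2ccccc2)cc1OCc1ccccc1 | intermediate
9 | (4-(benzyloxy)-2-{[2,4-bis(benzyloxy)phenyl]methoxy}-5-bromophenyl)[3,5-bis(benzyloxy)phenyl]methanone | O=C(c1cc(OCc2ccccc2)cc(OCc2ccccc2)c1)c1cc(Br)c(OCc2ccccc2)cc1OCc1ccc(OCc2ccccc2)cc1OCc1ccccc1 | intermediate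
10 | hydrazone of 9, E/Z mixture | NN=C(c1cc(OCc2ccccc2)cc(OCc2ccccc2)c1)c1cc(Br)c(OCc2ccccc2)cc1OCc1ccc(OCc2ccccc2)cc1OCc1ccccc1 | intermediate
11 | diaryldiazomethane from 10 | [N-]=[N+]=C(c1cc(OCc2ccccc2)cc(OCc2ccccc2)c1)c1cc(Br)c(OCc2ccccc2)cc1OCc1ccc(OCc2ccccc2)cc1OCc1ccccc1 | intermediate (not isolated)
12 | (2S,3R)-6-(benzyloxy)-2-[2,4-bis(benzyloxy)phenyl]-3-[3,5-bis(benzyloxy)phenyl]-5-bromo-2,3-dihydro-1-benzofuran, cis | C(c1ccccc1)Oc1cc(OCc2ccccc2)cc(c1)[C@@H]1c2cc(Br)c(OCc3ccccc3)cc2O[C@@H]1c1ccc(OCc2ccccc2)cc1OCc1ccccc1 | intermediate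
13 | (2R,3R)-6-(benzyloxy)-2-[2,4-bis(benzyloxy)phenyl]-3-[3,5-bis(benzyloxy)phenyl]-5-bromo-2,3-dihydro-1-benzofuran, trans | C(c1ccccc1)Oc1cc(OCc2ccccc2)cc(c1)[C@@H]1c2cc(Br)c(OCc3ccccc3)cc2O[C@H]1c1ccc(OCc2ccccc2)cc1OCc1ccccc1 | intermediate
14 | 5-lithio derivative of 13 | C(c1ccccc1)Oc1cc(OCc2ccccc2)cc(c1)[C@@H]1c2cc([Li])c(OCc3ccccc3)cc2O[C@H]1c1ccc(OCc2ccccc2)cc1OCc1ccccc1 | intermediate (not isolated)
15 | (2R,3R)-6-(benzyloxy)-2-[2,4-bis(benzyloxy)phenyl]-3-[3,5-bis(benzyloxy)phenyl]-2,3-dihydro-1-benzofuran-5-carbaldehyde | C(c1ccccc1)Oc1cc(OCc2ccccc2)cc(c1)[C@@H]1c2cc(C=O)c(OCc3ccccc3)cc2O[C@H]1c1ccc(OCc2ccccc2)cc1OCc1ccccc1 | intermediate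
16 | [(2R,3R)-6-(benzyloxy)-2-[2,4-bis(benzyloxy)phenyl]-3-[3,5-bis(benzyloxy)phenyl]-2,3-dihydro-1-benzofuran-5-yl]methanol | C(c1ccccc1)Oc1cc(OCc2ccccc2)cc(c1)[C@@H]1c2cc(CO)c(OCc3ccccc3)cc2O[C@H]1c1ccc(OCc2ccccc2)cc1OCc1ccccc1 | intermediate
17 | 4,7,7-trimethyl-6-thiabicyclo[3.2.1]octane (isothiocineole as a single enantiomer, written without its stereodescriptors here and in 18, 27, 28 and F12) | CC1CCC2CC1SC2(C)C | starting material
18 | 6-{[(2R,3R)-6-(benzyloxy)-2-[2,4-bis(benzyloxy)phenyl]-3-[3,5-bis(benzyloxy)phenyl]-2,3-dihydro-1-benzofuran-5-yl]methyl}-4,7,7-trimethyl-6-thiabicyclo[3.2.1]octan-6-ium tetrafluoroborate (configuration at sulfur not specified) | C(c1ccccc1)Oc1cc(OCc2ccccc2)cc(c1)[C@@H]1c2cc(C[S+]3C4CC(CCC4C)C3(C)C)c(OCc3ccccc3)cc2O[C@H]1c1ccc(OCc2ccccc2)cc1OCc1ccccc1.F[B-](F)(F)F | intermediate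
19 | 2,4-bis(benzyloxy)-1-ethenylbenzene | C=Cc1ccc(OCc2ccccc2)cc1OCc1ccccc1 | intermediate
20 | 4-bromo-2,6-difluorobenzaldehyde | O=Cc1c(F)cc(Br)cc1F | starting material
21 | 2,6-bis(benzyloxy)-4-bromobenzaldehyde | O=Cc1c(OCc2ccccc2)cc(Br)cc1OCc1ccccc1 | intermediate
22 | 2,6-bis(benzyloxy)-4-{(E)-2-[2,4-bis(benzyloxy)phenyl]ethenyl}benzaldehyde | O=Cc1c(OCc2ccccc2)cc(/C=C/c2ccc(OCc3ccccc3)cc2OCc2ccccc2)cc1OCc1ccccc1 | intermediate
23 | 2-(benzyloxy)-4-{(E)-2-[2,4-bis(benzyloxy)phenyl]ethenyl}-6-hydroxybenzaldehyde | O=Cc1c(O)cc(/C=C/c2ccc(OCc3ccccc3)cc2OCc2ccccc2)cc1OCc1ccccc1 | intermediate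
24 | 3-(benzyloxy)-2-{[3,5-bis(benzyloxy)phenyl](hydroxy)methyl}-5-{(E)-2-[2,4-bis(benzyloxy)phenyl]ethenyl}phenol, racemic | OC(c1cc(OCc2ccccc2)cc(OCc2ccccc2)c1)c1c(O)cc(/C=C/c2ccc(OCc3ccccc3)cc2OCc2ccccc2)cc1OCc1ccccc1 | intermediate
25 | 3-(benzyloxy)-2-{[3,5-bis(benzyloxy)phenyl](4-methylbenzenesulfonyl)methyl}-5-{(E)-2-[2,4-bis(benzyloxy)phenyl]ethenyl}phenol, racemic | Cc1ccc(cc1)S(=O)(=O)C(c1cc(OCc2ccccc2)cc(OCc2ccccc2)c1)c1c(O)cc(/C=C/c2ccc(OCc3ccccc3)cc2OCc2ccccc2)cc1OCc1ccccc1 | intermediate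
26 | 3-(benzyloxy)-2-{[3,5-bis(benzyloxy)phenyl]methylidene}-5-{(E)-2-[2,4-bis(benzyloxy)phenyl]ethenyl}cyclohexa-3,5-dien-1-one (ortho-quinone methide; exocyclic geometry not specified) | O=C1C=C(/C=C/c2ccc(OCc3ccccc3)cc2OCc2ccccc2)C=C(OCc2ccccc2)C1=Cc1cc(OCc2ccccc2)cc(OCc2ccccc2)c1 | intermediate (not isolated)
27 | benzylic sulfonium ylide from 18 | C(c1ccccc1)Oc1cc(OCc2ccccc2)cc(c1)[C@@H]1c2cc([CH-][S+]3C4CC(CCC4C)C3(C)C)c(OCc3ccccc3)cc2O[C@H]1c1ccc(OCc2ccccc2)cc1OCc1ccccc1 | intermediate (not isolated)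
28 | anti betaine (phenoxide and sulfonium) from 26 and 27 | C(c1ccccc1)Oc1cc(OCc2ccccc2)cc(c1)[C@@H]1c2cc([C@@H]([S+]3C4CC(CCC4C)C3(C)C)[C@H](c3cc(OCc4ccccc4)cc(OCc4ccccc4)c3)c3c([O-])cc(/C=C/c4ccc(OCc5ccccc5)cc4OCc4ccccc4)cc3OCc3ccccc3)c(OCc3ccccc3)cc2O[C@H]1c1ccc(OCc2ccccc2)cc1OCc1ccccc1 | intermediate (not isolated)
29 | (2R,3R)-4-(benzyloxy)-2-[(2R,3R)-6-(benzyloxy)-2-[2,4-bis(benzyloxy)phenyl]-3-[3,5-bis(benzyloxy)phenyl]-2,3-dihydro-1-benzofuran-5-yl]-6-{(E)-2-[2,4-bis(benzyloxy)phenyl]ethenyl}-3-[3,5-bis(benzyloxy)phenyl]-2,3-dihydro-1-benzofuran | C(c1ccccc1)Oc1cc(OCc2ccccc2)cc(c1)[C@@H]1c2cc([C@@H]3Oc4cc(/C=C/c5ccc(OCc6ccccc6)cc5OCc5ccccc5)cc(OCc5ccccc5)c4[C@H]3c3cc(OCc4ccccc4)cc(OCc4ccccc4)c3)c(OCc3ccccc3)cc2O[C@H]1c1ccc(OCc2ccccc2)cc1OCc1ccccc1 | intermediate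
30 | 4-[(E)-2-{(2R,3R)-2-[(2R,3R)-2-(2,4-dihydroxyphenyl)-3-(3,5-dihydroxyphenyl)-6-hydroxy-2,3-dihydro-1-benzofuran-5-yl]-3-(3,5-dihydroxyphenyl)-4-hydroxy-2,3-dihydro-1-benzofuran-6-yl}ethenyl]benzene-1,3-diol | Oc1cc(O)cc([C@@H]2c3cc([C@@H]4Oc5cc(/C=C/c6ccc(O)cc6O)cc(O)c5[C@H]4c4cc(O)cc(O)c4)c(O)cc3O[C@H]2c2ccc(O)cc2O)c1 | target

**Step count and risks**

Total step count: 20. Longest linear sequence: 12 steps (steps 2, 3, 5 to 12, 19 and 20 from 3; equally steps 1, 3, 5 to 12, 19 and 20 from 1).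

Steps most likely to fail:

1. Step 19 (proposed new method). The hindered ylide may add too slowly to the hindered methide carbon, so that the ortho-quinone methide dimerises or the sulfinate alkylates on the sulfonium salt; or facial selectivity may be poor and give mixtures of trans and cis rings. The fallback uses known chemistry, the carbene C–H insertion of step 8 applied to furan ring 2; it sets out from 23 and 16 and returns at 29. Mitsunobu etherification of phenol 23 with alcohol 16 (PPh3, DIAD, THF) would give the aryl benzyl ether aldehyde F1. Addition of Grignard reagent 7 would give the carbinol F2, and MnO2 the benzophenone F3. Hydrazine (n-BuOH, 120 °C, forcing because the ketone is flanked by two ortho oxygens) would give the hydrazone F4, and MnO2 the diazo compound F5. With Rh2(R-PTAD)4 this should undergo 1,5 C–H insertion to the cis isomer F6 (furan ring 2 as 2S,3R), and CF3CO2H would then epimerise C2 to give 29.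

2. Step 12. The benzylic C–S bond of so electron-rich a salt may ionise again (loss of sulfide, oligomerisation of the cation), or the acid may open furan ring 1 during salt formation. The fallback avoids any isolated sulfonium salt; it sets out from 15 and returns at ylide 27 and through it at 29. Condensation of 15 with 4-methylbenzenesulfonohydrazide would give the tosylhydrazone F7, and NaOMe its sodium salt F8. Warming F8 (MeCN, 40 °C, BnEt3NCl) would release the aryldiazomethane F9. Rh2(OAc)4 (1 mol %) would transfer the carbene to sulfide 17, used in excess so that the sulfide and not the phenol intercepts the carbene. This gives ylide 27 directly, which with 25 and Cs2CO3 in the same flask should give 29 as in step 19.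

3. Step 8. The electron-rich diazo compound may couple to the azine, or the very hydridic 2,4-dialkoxybenzylic C–H bond may react by stepwise hydride transfer with loss of cis and enantioselectivity. The fallback builds furan ring 1 by the annulation of step 19 and is open only once that step is validated; it sets out from 4 and 2 and returns at 13, bypassing 5 and 8 to 12. Grignard reagent 7 would add to salicylaldehyde 4 to give the diol F10, and sulfination as in step 18 would give the sulfone F11. Alcohol 2 would be converted with 17 (enantiomer matched to the configuration required in 13) and HBF4·OEt2 into the sulfonium salt F12. F11 and F12 would be joined with Cs2CO3 in CH2Cl2 to give 13 directly in the trans (2R,3R) form.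

**Further compounds**

F1 | step 19 | 2-(benzyloxy)-6-{[(2R,3R)-6-(benzyloxy)-2-[2,4-bis(benzyloxy)phenyl]-3-[3,5-bis(benzyloxy)phenyl]-2,3-dihydro-1-benzofuran-5-yl]methoxy}-4-{(E)-2-[2,4-bis(benzyloxy)phenyl]ethenyl}benzaldehyde | C(c1ccccc1)Oc1cc(OCc2ccccc2)cc(c1)[C@@H]1c2cc(COc3cc(/C=C/c4ccc(OCc5ccccc5)cc4OCc4ccccc4)cc(OCc4ccccc4)c3C=O)c(OCc3ccccc3)cc2O[C@H]1c1ccc(OCc2ccccc2)cc1OCc1ccccc1
F2 | step 19 | diaryl carbinol from F1 and 7 (both epimers at the carbinol carbon) | C(c1ccccc1)Oc1cc(OCc2ccccc2)cc(c1)[C@@H]1c2cc(COc3cc(/C=C/c4ccc(OCc5ccccc5)cc4OCc4ccccc4)cc(OCc4ccccc4)c3C(O)c3cc(OCc4ccccc4)cc(OCc4ccccc4)c3)c(OCc3ccccc3)cc2O[C@H]1c1ccc(OCc2ccccc2)cc1OCc1ccccc1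
F3 | step 19 | benzophenone from F2 | C(c1ccccc1)Oc1cc(OCc2ccccc2)cc(c1)[C@@H]1c2cc(COc3cc(/C=C/c4ccc(OCc5ccccc5)cc4OCc4ccccc4)cc(OCc4ccccc4)c3C(=O)c3cc(OCc4ccccc4)cc(OCc4ccccc4)c3)c(OCc3ccccc3)cc2O[C@H]1c1ccc(OCc2ccccc2)cc1OCc1ccccc1
F4 | step 19 | hydrazone of F3 (E/Z mixture) | C(c1ccccc1)Oc1cc(OCc2ccccc2)cc(c1)[C@@H]1c2cc(COc3cc(/C=C/c4ccc(OCc5ccccc5)cc4OCc4ccccc4)cc(OCc4ccccc4)c3C(=NN)c3cc(OCc4ccccc4)cc(OCc4ccccc4)c3)c(OCc3ccccc3)cc2O[C@H]1c1ccc(OCc2ccccc2)cc1OCc1ccccc1
F5 | step 19 | diaryldiazomethane from F4 | C(c1ccccc1)Oc1cc(OCc2ccccc2)cc(c1)[C@@H]1c2cc(COc3cc(/C=C/c4ccc(OCc5ccccc5)cc4OCc4ccccc4)cc(OCc4ccccc4)c3C(=[N+]=[N-])c3cc(OCc4ccccc4)cc(OCc4ccccc4)c3)c(OCc3ccccc3)cc2O[C@H]1c1ccc(OCc2ccccc2)cc1OCc1ccccc1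
F6 | step 19 | C2 epimer of 29 in furan ring 2 (furan ring 2 cis-2S,3R; furan ring 1 trans-2R,3R) | C(c1ccccc1)Oc1cc(OCc2ccccc2)cc(c1)[C@@H]1c2cc([C@H]3Oc4cc(/C=C/c5ccc(OCc6ccccc6)cc5OCc5ccccc5)cc(OCc5ccccc5)c4[C@H]3c3cc(OCc4ccccc4)cc(OCc4ccccc4)c3)c(OCc3ccccc3)cc2O[C@H]1c1ccc(OCc2ccccc2)cc1OCc1ccccc1
F7 | step 12 | (E)-4-methylbenzenesulfonohydrazone of 15 | C(c1ccccc1)Oc1cc(OCc2ccccc2)cc(c1)[C@@H]1c2cc(/C=N/NS(=O)(=O)c3ccc(C)cc3)c(OCc3ccccc3)cc2O[C@H]1c1ccc(OCc2ccccc2)cc1OCc1ccccc1
F8 | step 12 | sodium salt of F7 | C(c1ccccc1)Oc1cc(OCc2ccccc2)cc(c1)[C@@H]1c2cc(/C=N/[N-]S(=O)(=O)c3ccc(C)cc3)c(OCc3ccccc3)cc2O[C@H]1c1ccc(OCc2ccccc2)cc1OCc1ccccc1.[Na+]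
F9 | step 12 | aryldiazomethane from F8 | C(c1ccccc1)Oc1cc(OCc2ccccc2)cc(c1)[C@@H]1c2cc(C=[N+]=[N-])c(OCc3ccccc3)cc2O[C@H]1c1ccc(OCc2ccccc2)cc1OCc1ccccc1
F10 | step 8 | 5-(benzyloxy)-2-{[3,5-bis(benzyloxy)phenyl](hydroxy)methyl}-4-bromophenol, racemic | OC(c1cc(OCc2ccccc2)cc(OCc2ccccc2)c1)c1cc(Br)c(OCc2ccccc2)cc1O
F11 | step 8 | 5-(benzyloxy)-2-{[3,5-bis(benzyloxy)phenyl](4-methylbenzenesulfonyl)methyl}-4-bromophenol, racemic | Cc1ccc(cc1)S(=O)(=O)C(c1cc(OCc2ccccc2)cc(OCc2ccccc2)c1)c1cc(Br)c(OCc2ccccc2)cc1O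
F12 | step 8 | 6-{[2,4-bis(benzyloxy)phenyl]methyl}-4,7,7-trimethyl-6-thiabicyclo[3.2.1]octan-6-ium tetrafluoroborate (configuration at sulfur not specified) | [S+]1(Cc2ccc(OCc3ccccc3)cc2OCc2ccccc2)C2CC(CCC2C)C1(C)C.F[B-](F)(F)F
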